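## The problem

The target is a macrocyclic bis(bibenzyl). Four benzene rings are joined into a 20-membered ring by two CH2CH2 bridges (A–D and B–C) and two diaryl ether oxygens (A–O–B and C–O–D). Rings A and D are catechol-type: ring A has its ether oxygen para to the CH2 and an OH ortho to that oxygen, and ring D has its OH para to the CH2 and the ether oxygen ortho to the OH. Ring B is meta-linked and ring C para-linked, and neither carries a group that would activate it for nucleophilic aromatic substitution. There is no stereocentre, so the task is one of connectivity: two diaryl ethers to unactivated rings and the closure of a large ring. The electron-rich rings A and D and their phenols are oxidation-prone and should stay masked as methyl ethers until the last step. The ring A oxygen that ends up in the A–O–B ether needs a second mask that can be removed on its own. An aryl bromide reserved for the ring closure has to survive every earlier step, which excludes hydrogenation and strongly reducing metals once it is in place. Ring C carries an oxygen on C4, a benzylic carbon on C1 and four CH. This is the pattern that results when C3 and C6 of a 5-acyl-2-pyrone are bridged by the two carbons of an aryloxyacetylene and the lactone bridge leaves as CO2.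

## Retrosynthesis

**Unmasking.** The two O–CH3 bonds are cut first, so target 24 goes back to macrocyclic dimethyl ether 23. Methyl ethers are the only phenol masks that tolerate every reagent of the route, and BBr3 leaves diaryl ethers and bibenzyl bridges alone.

**Macrocycle.** In 23 the bond from the ring A oxygen to ring B is cut, giving the open-chain bromophenol 22. Cutting a bibenzyl C–C bond instead would need both diaryl ethers in place beforehand and a hydrogenation after ring closure. Cutting C–O–D would set the hindered ring D oxygen against an unactivated para-alkyl ring. The A–O–B cut needs only a guaiacol-type phenoxide and a meta-alkyl bromobenzene, and the bromine can be carried unchanged from 3-bromobenzyl bromide 15. The forward reaction is an intramolecular Ullmann etherification at high dilution.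

**Adjustment of 22.** The ring C benzylic CH2 of the B–C bridge is traced to a ketone and the free ring A phenol to its MOM ether, giving seco deoxybenzoin 19. The ketone is the acceptor group that the pyrone chemistry requires. Ketone and acetal both respond to Et3SiH in trifluoroacetic acid, so one operation should clear both.

**Ring C.** In 19 two C–C bonds of ring C are cut: C2–C3 and C4–C5, counting from the acyl-bearing carbon as C1. This gives aryl ethynyl ether 12 and coumalyl ketone 17, with bicyclic lactone 18 as the transient link between them. The neighbouring cut, the C4–O bond by nucleophilic aromatic substitution, is sound chemistry and is kept as insurance. The ring construction is preferred because it makes the C–O–D ether from a phenol without any aryl–oxygen coupling, and it joins a two-ring fragment to a one-ring fragment in the same event. The forward reaction has to be regioselective (oxygen para to acyl) and has to outrun decomposition of the ynol ether.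

**Coumalyl ketone.** In 17 the bond between the ketone carbon and its CH2 is cut, leading to coumaloyl chloride 14 and 3-bromobenzylzinc bromide 16. These come from coumalic acid 13 and 3-bromobenzyl bromide 15. Coumalic acid already has the carboxyl on C5 of the pyrone. The forward acylation must be faster than conjugate attack at C6, which argues for a soft zinc reagent under palladium catalysis.

**Ynol ether.** The O–C(sp) bond of 12 is cut. The two alkyne carbons come from trichloroethylene by way of E-dichlorovinyl ether 9, chloroalkyne 10 and lithium acetylide 11. This step exposes phenol 8, the ring D oxygen.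

**A–D bibenzyl.** The A–D bridge of 8 is traced to the C=C bond of stilbene 7, formed by Wittig reaction of ylide 6 (from phosphonium salt 3) with aldehyde 5. A benzyl group on the ring D oxygen is chosen because the hydrogenation that saturates the alkene frees exactly that phenol. MOM on the ring A oxygen survives hydrogenation, carbonate, n-BuLi at low temperature and heat, and leaves only in acid. Salt 3 comes from commercial O-benzylisovanillin 1 through alcohol 2, and aldehyde 5 from vanillin 4.

## Roads not taken

**Alternative 1:** The cut is the same A–O–B bond as in the chosen plan, but reached through a 21-membered aryl ester, macrolactone A1, in which the ring A oxygen is acylated by a ring B carboxyl. Ni(cod)2 (zerovalent nickel) with a chelating bisphosphine would insert into the acyl–oxygen bond, lose CO and reductively eliminate to the target dimethyl ether A2, which is the same compound as 23.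
- Merits: macrolactonisation is among the most dependable large-ring closures and would probably beat an Ullmann macro-etherification in efficiency. The C–O bond then forms within a ring, so dilution matters less at that stage, and no aryl halide is needed.
- Weak points: decarbonylative etherification is established mainly for esters of heteroaromatic acids and electron-poor partners. A1 is a plain benzoate of an ortho-methoxy, electron-rich phenol, so oxidative addition into the acyl–oxygen bond is less favourable, and the CO set free can tie up nickel at the temperatures required. A ring contraction of this kind on a macrolactone would also be a new substrate class.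
- Comparison: it needs two operations (lactonise, contract) where the chosen plan needs one, and it leaves the C–O–D ether to be made by other means. Against the better ring-closing step of this road, the chosen plan sets a well-tested copper etherification with a boronic acid variant in reserve.

**Alternative 2:** The cut is the C–O–D bond, closed last. Anodic oxidation of seco bisphenol A3 (ring C as a 2,6-dichlorophenol, ring D as a 2,6-dibromophenol) followed by zinc reduction would join the ring C oxygen to a bromine-bearing ortho carbon of ring D and give the trihalogenated macrocycle A4.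
- Merits: the method makes a diaryl ether to an unactivated ring without base or transition metal, forms the hindered C–O–D bond and the macrocycle in one operation, and places the ring D oxygen correctly through the ortho halogen.
- Weak points: ring C of the target has no ortho substituents, so the two chlorines and the remaining bromine are pure auxiliaries. They cost selective halogenations before and three hydrogenolyses after. The oxidation passes through dienone intermediates whose partition between inter- and intramolecular capture is hard to predict for a 20-membered ring. The A–O–B ether still has to be made by a coupling beforehand.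
- Comparison: this road is better in that one step does what the chosen plan spreads over cycloaddition and Ullmann closure. The chosen plan answers with no auxiliary atoms, no redox detour, and a C–O–D ether formed convergently from a simple phenol.

**Alternative 3:** The cut is the bond from ring C to the B–C bridge. Pd(OAc)2 with P(o-tol)3 would couple the ring C iodide of seco compound A5 with the terminal carbon of its ring B styrene and close the ring as the macrocyclic E-stilbene A6. Hydrogenation of A6 would then give A2.
- Merits: Heck coupling of an aryl iodide with a styrene is tolerant and reliable, the terminal alkene carbon is unhindered, and the later hydrogenation is trivial. As a ring-closing event it is probably at least as dependable as the Ullmann closure used here.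
- Weak points: both diaryl ethers of A5 must be made first by intermolecular couplings to unactivated rings, one of them next to a methoxy group. An E-stilbene inside the 20-membered ring adds strain that the saturated bridge does not have. Attack at the internal alkene carbon would give a 19-membered 1,1-diarylethene. One extra step follows ring closure.
- Comparison: the chosen plan spends its key step on the ether that is hardest to make by coupling and needs no reduction after cyclisation. It accepts in exchange a less documented dienophile.

Key step: step 10

Remark on the chemistry: the target has no stereocentre and its 20-membered ring is taken to be conformationally mobile, so no stereochemical element has to be set. The only stereodescriptor in the route is the E geometry of dichlorovinyl ether 9.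

## Route

Step 1
Reactants: 1 3-benzyloxy-4-methoxybenzaldehyde (O-benzylisovanillin)
Product: 2 (3-benzyloxy-4-methoxyphenyl)methanol
Conditions: NaBH4, MeOH, 0 °C
Reagents that add atoms: none
Why: Borohydride reduction of an aromatic aldehyde to the benzylic alcohol; the benzyl and methyl ethers are inert.

Step 2
Reactants: 2 (3-benzyloxy-4-methoxyphenyl)methanol
Product: 3 (3-benzyloxy-4-methoxybenzyl)triphenylphosphonium bromide
Conditions: PPh3·HBr, MeCN, reflux
Reagents that add atoms: triphenylphosphine hydrobromide, [Br-].[PH+](c1ccccc1)(c1ccccc1)c1ccccc1
Why: The electron-rich benzylic alcohol ionises under the acidic salt and is captured by triphenylphosphine, a standard one-step phosphonium salt formation that avoids a separate benzylic halide.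

Step 3
Reactants: 4 vanillin
Product: 5 3-methoxy-4-(methoxymethoxy)benzaldehyde
Conditions: MOMCl, i-Pr2NEt, CH2Cl2, 0 °C to rt
Reagents that add atoms: chloromethyl methyl ether, COCCl
Why: O-alkylation of the phenol to its methoxymethyl acetal, which will later withstand base, hydrogenation, n-BuLi at low temperature and heat.

Step 4
Reactants: 3 (3-benzyloxy-4-methoxybenzyl)triphenylphosphonium bromide; 5 3-methoxy-4-(methoxymethoxy)benzaldehyde
Product: 7 2-benzyloxy-1-methoxy-4-{2-[3-methoxy-4-(methoxymethoxy)phenyl]ethenyl}benzene (E/Z mixture), via phosphorus ylide 6 (not isolated)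
Conditions: t-BuOK, THF, 0 °C to rt
Reagents that add atoms: none
Why: Wittig olefination of a semi-stabilised benzylic ylide with an aromatic aldehyde; the E/Z ratio is irrelevant because the alkene is saturated in the next step.

Step 5
Reactants: 7 2-benzyloxy-1-methoxy-4-{2-[3-methoxy-4-(methoxymethoxy)phenyl]ethenyl}benzene
Product: 8 2-methoxy-5-{2-[3-methoxy-4-(methoxymethoxy)phenyl]ethyl}phenol
Conditions: H2 (1 atm), 10% Pd/C, EtOAc–EtOH, rt
Reagents that add atoms: none
Why: Catalytic hydrogenation saturates the stilbene and hydrogenolyses the benzyl ether in one operation, freeing only the ring D phenol; the MOM acetal and methyl ethers are stable.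

Step 6
Reactants: 8 2-methoxy-5-{2-[3-methoxy-4-(methoxymethoxy)phenyl]ethyl}phenol
Product: 9 2-[(E)-1,2-dichloroethenyloxy]-1-methoxy-4-{2-[3-methoxy-4-(methoxymethoxy)phenyl]ethyl}benzene
Conditions: Cl2C=CHCl, K2CO3, DMF, 70 °C
Reagents that add atoms: trichloroethylene, ClC=C(Cl)Cl
Why: Carbonate eliminates HCl from trichloroethylene to dichloroacetylene, to which the phenoxide adds in anti fashion; protonation then gives the E-dichlorovinyl ether, a known way of attaching a two-carbon alkyne precursor to a phenol oxygen.

Step 7
Reactants: 9 2-[(E)-1,2-dichloroethenyloxy]-1-methoxy-4-{2-[3-methoxy-4-(methoxymethoxy)phenyl]ethyl}benzene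
Product: 12 2-ethynyloxy-1-methoxy-4-{2-[3-methoxy-4-(methoxymethoxy)phenyl]ethyl}benzene, via chloroethynyl ether 10 (not isolated), via lithium aryloxyacetylide 11 (not isolated)
Conditions: n-BuLi (2.3 equiv), THF, −78 to −40 °C; then H2O, −78 °C; used at once
Reagents that add atoms: none
Why: Deprotonation and loss of LiCl give the chloroalkyne, chlorine–lithium exchange gives the acetylide, and protonation gives the terminal aryl ynol ether (the established dichlorovinyl ether route to ynol ethers); at −78 °C these steps are much faster than ortho-lithiation next to the MOM ether.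

Step 8
Reactants: 13 coumalic acid
Product: 14 2-oxo-2H-pyran-5-carbonyl chloride (coumaloyl chloride)
Conditions: SOCl2, DMF (cat.), toluene, 80 °C
Reagents that add atoms: thionyl chloride, O=S(Cl)Cl
Why: Standard acid chloride formation; coumaloyl chloride is a known, isolable compound and the pyrone ring is stable to these conditions.

Step 9
Reactants: 14 2-oxo-2H-pyran-5-carbonyl chloride; 15 3-bromobenzyl bromide
Product: 17 5-[(3-bromophenyl)acetyl]-2H-pyran-2-one, via 3-bromobenzylzinc bromide 16 (not isolated)
Conditions: 15, Zn dust, LiCl, THF, 25 °C; then 14, PdCl2(PPh3)2 (2 mol %), THF, 0 °C to rt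
Reagents that add atoms: none
Why: Zinc inserts into the benzylic C–Br bond and leaves the aryl bromide alone; Negishi acylation of the acid chloride follows, since oxidative addition of the acyl chloride to zerovalent palladium at 0 °C outpaces that of the aryl bromide and the soft zinc reagent does not attack the pyrone ring.

Step 10
Reactants: 12 2-ethynyloxy-1-methoxy-4-{2-[3-methoxy-4-(methoxymethoxy)phenyl]ethyl}benzene; 17 5-[(3-bromophenyl)acetyl]-2H-pyran-2-one
Product: 19 2-(3-bromophenyl)-1-[4-(2-methoxy-5-{2-[3-methoxy-4-(methoxymethoxy)phenyl]ethyl}phenoxy)phenyl]ethanone, via bicyclic lactone 18 (not isolated)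
Conditions: 12 (1 equiv), 17 (1.5 equiv), BHT (cat.), toluene (0.5 M), 90 °C, sealed tube, acid-free glassware
Reagents that add atoms: none
Why: The electron-poor diene C3=C4–C5=C6 of pyrone 17 and the electron-rich alkyne 12 should combine in an inverse-electron-demand Diels–Alder reaction to the 2-oxabicyclo[2.2.2]octadienone 18, which loses CO2 by retro-Diels–Alder reaction at the same temperature and delivers ring C already aromatic, the alkyne supplying the oxidation level. The closest known reaction type is the cycloaddition of coumalate esters with enol ethers, ketene acetals, alkoxyalkynes and ynamines, which gives para-substituted benzoates after CO2 loss; an aryloxyalkyne and a 5-acyl in place of a 5-alkoxycarbonyl group are new substrates for this known reaction. Ring C is closed by an intermolecular [4+2] cycloaddition that forms two C–C bonds (alkyne CH to pyrone C6, alkyne C–OAr to pyrone C3), followed by cycloreversion of the lactone bridge. No stereocentre remains, because the two bridgehead carbons of racemic 18 become sp2 carbons of ring C. The selectivity needed is regiochemical: C6 is β to the ketone, vinylogously conjugated to the lactone carbonyl and bound to the ring oxygen, so it carries the largest LUMO coefficient, while the HOMO of 12 is largest at its terminal carbon; the asynchronous transition state joins these two atoms first and places the aryloxy carbon on C3, para to the acyl group. The ketone is a stronger acceptor than the ester of a coumalate, which should lower the temperature needed and spare the ynol ether; excess 17, high concentration and a radical inhibitor serve the same end. The aryl bromide, the MOM ether, the methyl ethers and the enolisable CH2 are spectators under neutral thermal conditions.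

Step 11
Reactants: 19 2-(3-bromophenyl)-1-[4-(2-methoxy-5-{2-[3-methoxy-4-(methoxymethoxy)phenyl]ethyl}phenoxy)phenyl]ethanone
Product: 22 4-[2-(3-{4-[2-(3-bromophenyl)ethyl]phenoxy}-4-methoxyphenyl)ethyl]-2-methoxyphenol, via phenol ketone 20 (not isolated), via benzylic carbinol 21 (not isolated)
Conditions: Et3SiH (5 equiv), CF3CO2H, CH2Cl2, 0 °C to rt
Reagents that add atoms: none
Why: Ionic hydrogenation: the acid cleaves the MOM acetal, and the protonated para-aryloxy aryl ketone takes up hydride twice by way of the carbinol and its stabilised benzylic cation; excess silane also reduces the methoxymethyl cation, so it cannot alkylate the electron-rich rings.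

Step 12
Reactants: 22 4-[2-(3-{4-[2-(3-bromophenyl)ethyl]phenoxy}-4-methoxyphenyl)ethyl]-2-methoxyphenol
Product: 23 macrocyclic dimethyl ether (20-membered ring; rings A and D as methyl ethers)
Conditions: CuI (0.3 equiv), N,N-dimethylglycine hydrochloride (0.9 equiv), Cs2CO3 (3 equiv), 1,4-dioxane, 100 °C, slow addition to 0.003 M
Reagents that add atoms: none
Why: Ligand-accelerated intramolecular Ullmann diaryl ether synthesis; amino acid ligands allow aryl bromides and ortho-substituted phenols to couple near 100 °C, and high dilution favours closure of the unstrained 20-membered ring over oligomerisation.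

Step 13
Reactants: 23 macrocyclic dimethyl ether
Product: 24 target bisphenol CNP0329842.0
Conditions: BBr3, CH2Cl2, −78 °C to rt; then H2O
Reagents that add atoms: none
Why: Lewis-acid cleavage of both aryl methyl ethers; diaryl ethers and bibenzyl bridges are untouched by BBr3.

## Compound list

1 | 3-benzyloxy-4-methoxybenzaldehyde (O-benzylisovanillin) | COc1ccc(C=O)cc1OCc1ccccc1 | starting material
2 | (3-benzyloxy-4-methoxyphenyl)methanol | COc1ccc(CO)cc1OCc1ccccc1 | intermediate
3 | (3-benzyloxy-4-methoxybenzyl)triphenylphosphonium bromide | COc1ccc(C[P+](c2ccccc2)(c2ccccc2)c2ccccc2)cc1OCc1ccccc1.[Br-] | intermediate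
4 | vanillin | COc1cc(C=O)ccc1O | starting material
5 | 3-methoxy-4-(methoxymethoxy)benzaldehyde | COCOc1ccc(C=O)cc1OC | intermediate
6 | (3-benzyloxy-4-methoxybenzylidene)triphenylphosphorane (ylide, not isolated) | COc1ccc(C=P(c2ccccc2)(c2ccccc2)c2ccccc2)cc1OCc1ccccc1 | intermediate
7 | 2-benzyloxy-1-methoxy-4-{2-[3-methoxy-4-(methoxymethoxy)phenyl]ethenyl}benzene (E/Z mixture) | COCOc1ccc(C=Cc2ccc(OC)c(OCc3ccccc3)c2)cc1OC | intermediate
8 | 2-methoxy-5-{2-[3-methoxy-4-(methoxymethoxy)phenyl]ethyl}phenol | COCOc1ccc(CCc2ccc(OC)c(O)c2)cc1OC | intermediate
9 | 2-[(E)-1,2-dichloroethenyloxy]-1-methoxy-4-{2-[3-methoxy-4-(methoxymethoxy)phenyl]ethyl}benzene | COCOc1ccc(CCc2ccc(OC)c(O/C(Cl)=C\Cl)c2)cc1OC | intermediate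
10 | 2-(chloroethynyloxy)-1-methoxy-4-{2-[3-methoxy-4-(methoxymethoxy)phenyl]ethyl}benzene (not isolated) | COCOc1ccc(CCc2ccc(OC)c(OC#CCl)c2)cc1OC | intermediate
11 | lithium acetylide of 12 (not isolated) | COCOc1ccc(CCc2ccc(OC)c(OC#C[Li])c2)cc1OC | intermediate
12 | 2-ethynyloxy-1-methoxy-4-{2-[3-methoxy-4-(methoxymethoxy)phenyl]ethyl}benzene | COCOc1ccc(CCc2ccc(OC)c(OC#C)c2)cc1OC | intermediate
13 | coumalic acid | O=C1C=CC(=CO1)C(=O)O | starting material
14 | 2-oxo-2H-pyran-5-carbonyl chloride | O=C1C=CC(=CO1)C(=O)Cl | intermediate
15 | 3-bromobenzyl bromide | BrCc1cccc(Br)c1 | starting material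
16 | 3-bromobenzylzinc bromide (not isolated) | Br[Zn]Cc1cccc(Br)c1 | intermediate
17 | 5-[(3-bromophenyl)acetyl]-2H-pyran-2-one | O=C1C=CC(C(=O)Cc2cccc(Br)c2)=CO1 | intermediate
18 | 2-oxabicyclo[2.2.2]octa-5,7-dien-3-one adduct of 12 and 17 (racemic, not isolated) | O=C1OC2C=C(Oc3cc(CCc4ccc(OCOC)c(OC)c4)ccc3OC)C1C=C2C(=O)Cc1cccc(Br)c1 | intermediate
19 | 2-(3-bromophenyl)-1-[4-(2-methoxy-5-{2-[3-methoxy-4-(methoxymethoxy)phenyl]ethyl}phenoxy)phenyl]ethanone | COc1ccc(CCc2ccc(OCOC)c(OC)c2)cc1Oc1ccc(cc1)C(=O)Cc1cccc(Br)c1 | intermediate
20 | 2-(3-bromophenyl)-1-(4-{5-[2-(4-hydroxy-3-methoxyphenyl)ethyl]-2-methoxyphenoxy}phenyl)ethanone (not isolated) | COc1ccc(CCc2ccc(O)c(OC)c2)cc1Oc1ccc(cc1)C(=O)Cc1cccc(Br)c1 | intermediate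
21 | 4-[2-(3-{4-[2-(3-bromophenyl)-1-hydroxyethyl]phenoxy}-4-methoxyphenyl)ethyl]-2-methoxyphenol (racemic, not isolated) | COc1ccc(CCc2ccc(O)c(OC)c2)cc1Oc1ccc(cc1)C(O)Cc1cccc(Br)c1 | intermediate
22 | 4-[2-(3-{4-[2-(3-bromophenyl)ethyl]phenoxy}-4-methoxyphenyl)ethyl]-2-methoxyphenol | COc1ccc(CCc2ccc(O)c(OC)c2)cc1Oc1ccc(cc1)CCc1cccc(Br)c1 | intermediate
23 | macrocyclic dimethyl ether of the target | COc1cc2ccc1Oc1cccc(c1)CCc1ccc(cc1)Oc1cc(ccc1OC)CC2 | intermediate
24 | CNP0329842.0 (macrocyclic bisphenol) | Oc1cc2ccc1Oc1cccc(c1)CCc1ccc(cc1)Oc1cc(ccc1O)CC2 | target

## Step count and least certain steps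

Total: 13 steps. Longest linear sequence: 10 steps (steps 1, 2, 4, 5, 6, 7, 10, 11, 12, 13).

**Step 10 (key step).**
- What may go wrong: self-oligomerisation or adventitious hydration of the terminal aryloxyalkyne before the diene intercepts it. An aryloxy group is a weaker donor than an alkoxy or amino group, so the cycloaddition may need more heat than the alkyne tolerates. Hetero-Diels–Alder addition across the acyl enone unit is a second possible diversion.
- Fallback: it gives up the pyrone construction of ring C and sets out from phenol 8. Nucleophilic aromatic substitution on 4-fluorobenzaldehyde (K2CO3, DMF, 120 °C) gives 4-(2-methoxy-5-{2-[3-methoxy-4-(methoxymethoxy)phenyl]ethyl}phenoxy)benzaldehyde F1. Addition of the zinc reagent 16 in THF gives the MOM-protected carbinol F2. The conditions of step 11 then ionise and reduce the carbinol and remove the acetal, so the route is rejoined at 22.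

**Step 9.**
- What may go wrong: conjugate attack of the benzylzinc reagent at C6 of the pyrone with ring opening, or insertion of palladium into the aryl C–Br bond in competition with acylation.
- Fallback: it keeps ring C as a pyrone-derived ring but moves the ketone-forming step to a plain benzoate. It sets out from 12 and commercial methyl coumalate. Cycloaddition under the conditions of step 10 passes through the bicyclic lactone adduct F3 and gives the methyl 4-aryloxybenzoate F4. Me(MeO)NH·HCl and i-PrMgCl convert this into the Weinreb amide F5. 3-Bromobenzylmagnesium bromide F6, prepared from 15 and magnesium in Et2O, adds once to give ketone 19, where the route is rejoined.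

**Step 7.**
- What may go wrong: loss of the terminal ynol ether by hydration or oligomerisation during work-up and concentration, and ortho-lithiation beside the MOM ether if the temperature drifts upward.
- Fallback: it sets out from 9 and quenches acetylide 11 with Me3SiCl instead of water, giving the storable (trimethylsilyl)ethynyl ether F7. Heating F7 with 17 gives, through the silylated bicyclic lactone F8, the ring C silylated seco ketone F9, with silicon ortho to the aryloxy group. The trifluoroacetic acid of step 11 removes the silyl group by ipso-protonation while reducing the ketone and cleaving the acetal, so the route is rejoined at 22.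

**Step 12.**
- What may go wrong: intermolecular etherification outrunning ring closure, and protodebromination, because the 2-methoxyphenoxide is hindered and the bromide unactivated.
- Fallback: it sets out from 22. Borylation with tetrahydroxydiboron (Pd(OAc)2, XPhos, KOAc, EtOH, 80 °C) gives the boronic acid F10. A Chan–Lam coupling (Cu(OAc)2, pyridine, 4 Å molecular sieves, CH2Cl2, air, rt, high dilution) closes the same A–O–B bond oxidatively at room temperature and rejoins the route at 23.

## Further compounds

F1 | step 10 | 4-(2-methoxy-5-{2-[3-methoxy-4-(methoxymethoxy)phenyl]ethyl}phenoxy)benzaldehyde | COCOc1ccc(CCc2ccc(OC)c(Oc3ccc(C=O)cc3)c2)cc1OC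
F2 | step 10 | 2-(3-bromophenyl)-1-[4-(2-methoxy-5-{2-[3-methoxy-4-(methoxymethoxy)phenyl]ethyl}phenoxy)phenyl]ethanol (racemic) | COCOc1ccc(CCc2ccc(OC)c(Oc3ccc(cc3)C(O)Cc3cccc(Br)c3)c2)cc1OC
F3 | step 9 | bicyclic lactone adduct of 12 and methyl coumalate (racemic, not isolated) | O=C1OC2C=C(Oc3cc(CCc4ccc(OCOC)c(OC)c4)ccc3OC)C1C=C2C(=O)OC
F4 | step 9 | methyl 4-(2-methoxy-5-{2-[3-methoxy-4-(methoxymethoxy)phenyl]ethyl}phenoxy)benzoate | COC(=O)c1ccc(Oc2cc(CCc3ccc(OCOC)c(OC)c3)ccc2OC)cc1
F5 | step 9 | N-methoxy-N-methyl-4-(2-methoxy-5-{2-[3-methoxy-4-(methoxymethoxy)phenyl]ethyl}phenoxy)benzamide | CON(C)C(=O)c1ccc(Oc2cc(CCc3ccc(OCOC)c(OC)c3)ccc2OC)cc1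
F6 | step 9 | 3-bromobenzylmagnesium bromide | Br[Mg]Cc1cccc(Br)c1
F7 | step 7 | 1-methoxy-4-{2-[3-methoxy-4-(methoxymethoxy)phenyl]ethyl}-2-[(trimethylsilyl)ethynyloxy]benzene | COCOc1ccc(CCc2ccc(OC)c(OC#C[Si](C)(C)C)c2)cc1OC
F8 | step 7 | silylated bicyclic lactone adduct of F7 and 17 (racemic, not isolated) | O=C1OC2C([Si](C)(C)C)=C(Oc3cc(CCc4ccc(OCOC)c(OC)c4)ccc3OC)C1C=C2C(=O)Cc1cccc(Br)c1
F9 | step 7 | 2-(3-bromophenyl)-1-[4-(2-methoxy-5-{2-[3-methoxy-4-(methoxymethoxy)phenyl]ethyl}phenoxy)-3-(trimethylsilyl)phenyl]ethanone | COc1ccc(CCc2ccc(OCOC)c(OC)c2)cc1Oc1ccc(cc1[Si](C)(C)C)C(=O)Cc1cccc(Br)c1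
F10 | step 12 | {3-[2-(4-{5-[2-(4-hydroxy-3-methoxyphenyl)ethyl]-2-methoxyphenoxy}phenyl)ethyl]phenyl}boronic acid | COc1ccc(CCc2ccc(O)c(OC)c2)cc1Oc1ccc(cc1)CCc1cccc(c1)B(O)O
A1 | alternative 1 | 21-membered macrolactone (ring A aryl ester of the ring B carboxylic acid) | COc1cc2ccc1OC(=O)c1cccc(c1)CCc1ccc(cc1)Oc1cc(ccc1OC)CC2
A2 | alternative 1 | target dimethyl ether (same compound as 23) | COc1cc2ccc1Oc1cccc(c1)CCc1ccc(cc1)Oc1cc(ccc1OC)CC2
A3 | alternative 2 | seco bisphenol with 2,6-dichlorophenol ring C and 2,6-dibromophenol ring D | COc1cc(CCc2cc(Br)c(O)c(Br)c2)ccc1Oc1cccc(c1)CCc1cc(Cl)c(O)c(Cl)c1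
A4 | alternative 2 | trihalogenated macrocyclic monomethyl ether | COc1cc2ccc1Oc1cccc(c1)CCc1cc(Cl)c(c(Cl)c1)Oc1cc(cc(Br)c1O)CC2
A5 | alternative 3 | seco ring C iodide with ring B styrene | COc1cc(CCc2ccc(OC)c(Oc3ccc(I)cc3)c2)ccc1Oc1cccc(C=C)c1
A6 | alternative 3 | macrocyclic E-stilbene dimethyl ether | COc1cc2ccc1Oc1cccc(c1)/C=C/c1ccc(cc1)Oc1cc(ccc1OC)CC2
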